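The route rests on disconnecting ring C of the middle flavan unit at C3–C4 and O1–C2: the vicinal 3-OH/4-O-ether pair is read as a 3,4-epoxide opened at benzylic C4 by the 4-hydroxyl of the lower unit. The key step unites a salicylaldehyde (ring A of the middle unit, already carrying the upper epicatechin at C8) with a chiral 2-arylvinylsulfonium salt: oxa-Michael addition gives a sulfonium ylide whose carbon (C3) attacks the formyl carbon (C4), closing the pyran and then the oxirane in one operation and setting C2, C3 and C4. The aldehyde oxygen ends as the 3-hydroxyl; the epoxide oxygen lies syn to the 2-aryl group, as the 2,3-cis target requires.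

Key step: step 13

Abbreviations: TBS = tert-butyldimethylsilyl, TES = triethylsilyl. Flavan numbering (O1, C2, C3, C4, C4a to C8a) is used for each unit; upper, middle and lower unit mean the 4β→8-linked epicatechin, the central flavan and the ether-bound unit of the (2S,3S) series.

Assumption: the ylide of the (1S,4S,5S) sulfide is taken to react through the face remote from its gem-dimethyl carbon with the ylide substituent syn to the sulfur lone pair, which corresponds to the (2R,3R) series of the new ring; were the sense opposite, the mirror-image sulfide from (R)-limonene would be used.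

Step 1
Reactants: 1 (−)-epicatechin
Product: 2 5,7,3',4'-tetra-O-TBS-(−)-epicatechin (3-OH free)
Conditions: TBSCl (4.4 equiv), imidazole, DMF, 0 °C to rt
Reagents that add atoms: tert-butyldimethylsilyl chloride, CC(C)(C)[Si](C)(C)Cl
Why: Silylation of the four phenols, which react far faster than the hindered axial secondary 3-hydroxyl, so that the latter should stay free.

Step 2
Reactants: 2 5,7,3',4'-tetra-O-TBS-(−)-epicatechin
Product: 3 (2R,3R,4S)-4-(2-ethoxyethoxy)-5,7,3',4'-tetra-O-TBS-flavan-3-ol (4β-alkoxy; 3,4-trans)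
Conditions: DDQ (2 equiv), 2-ethoxyethanol (5 equiv), CH2Cl2, rt
Reagents that add atoms: 2-ethoxyethanol, CCOCCO
Why: DDQ benzylic oxidation, in which hydride is abstracted from C4 with help of O1 and ring A and the alcohol captures the cation on the face opposite the 3-hydroxyl and the 2-aryl group, which sets C4 as 4β.

Step 3
Reactants: 3 (2R,3R,4S)-4-(2-ethoxyethoxy)-5,7,3',4'-tetra-O-TBS-flavan-3-ol; 4 2,4,6-trihydroxybenzaldehyde
Product: 5 4β-(3-formyl-2,4,6-trihydroxyphenyl)-5,7,3',4'-tetra-O-TBS-epicatechin (2,3-cis-3,4-trans)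
Conditions: Yb(OTf)3 (0.2 equiv), 4 (5 equiv), THF/CH2Cl2, 0 °C to rt
Reagents that add atoms: none
Why: Friedel–Crafts alkylation, in which the Lewis acid ionises the chelating 4-alkoxy group and the arene (its two free positions are equivalent, and it is used in excess against self-condensation) attacks the C4 cation trans to the 3-hydroxyl, which should give the 4β-aryl product.

Step 4
Reactants: 5 4β-(3-formyl-2,4,6-trihydroxyphenyl)-5,7,3',4'-tetra-O-TBS-epicatechin
Product: 6 4β-[3-formyl-2-hydroxy-4,6-bis(TBS-oxy)phenyl]-5,7,3',4'-tetra-O-TBS-epicatechin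
Conditions: TBSCl (2.1 equiv), imidazole, DMF/CH2Cl2, −20 to 0 °C
Reagents that add atoms: tert-butyldimethylsilyl chloride, CC(C)(C)[Si](C)(C)Cl
Why: Kinetically selective silylation, in which the hydroxyl para to the formyl group and the less hindered ortho hydroxyl should react, while the hydroxyl flanked by the flavanyl group and hydrogen-bonded to the aldehyde (the future O1) should remain.

Step 5
Reactants: 7 3,4-bis(TBS-oxy)benzaldehyde
Product: 8 3,4-bis(TBS-oxy)styrene
Conditions: Ph3PCH3Br (1.3 equiv), KOt-Bu (1.2 equiv), THF, 0 °C; then 7, 0 °C to rt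
Reagents that add atoms: methyltriphenylphosphonium bromide, C[P+](c1ccccc1)(c1ccccc1)c1ccccc1.[Br-]
Why: Wittig methylenation of a non-enolisable aryl aldehyde, with the base consumed in ylide formation before the silyl ethers are exposed.

Step 6
Reactants: 9 (S)-(−)-limonene
Product: 10 (1S,4S,5S)-isothiocineole [(1S,4S,5S)-4,7,7-trimethyl-6-thiabicyclo[3.2.1]octane]
Conditions: S8, γ-terpinene, neat, 110 °C
Reagents that add atoms: sulfur, S1SSSSSSS1
Why: Radical thiol–ene-type bicyclisation, in which sulfur adds across both alkenes of limonene with hydrogen transfer from γ-terpinene and the stereocentre of limonene fixes the bridged skeleton (a known one-step preparation of this sulfide).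

Step 7
Reactants: 10 (1S,4S,5S)-isothiocineole
Product: 11 (1S,4S,5S)-isothiocineole S-oxide (oxygen exo)
Conditions: NaIO4 (1.05 equiv), MeOH/H2O, 0 °C
Reagents that add atoms: sodium periodate, [Na+].[O-]I(=O)(=O)=O
Why: Sulfide-to-sulfoxide oxidation, with oxygen delivered to the less hindered exo lone pair and no over-oxidation expected at one equivalent.

Step 8
Reactants: 11 (1S,4S,5S)-isothiocineole S-oxide; 8 3,4-bis(TBS-oxy)styrene
Product: 13 S-[(E)-2-(3,4-bis(TBS-oxy)phenyl)ethenyl]-(1S,4S,5S)-isothiocineolium triflate (alkenyl group exo on sulfur), via S-triflyloxysulfonium triflate 12 (not isolated)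
Conditions: Tf2O (1.05 equiv), CH2Cl2, −78 °C; then 8 and 2,6-di-tert-butylpyridine, −78 to 0 °C
Reagents that add atoms: triflic anhydride, O=S(=O)(OS(=O)(=O)C(F)(F)F)C(F)(F)F
Why: Interrupted Pummerer-type alkenylation, in which the terminal alkene carbon attacks the electrophilic sulfur and the benzylic cation loses the proton next to sulfur to give the (E)-alkenylsulfonium salt with carbon on the open exo side; the normal Pummerer path is disfavoured because one carbon next to sulfur is quaternary and the other is a ring-fusion CH.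

Step 9
Reactants: 14 (+)-epicatechin
Product: 15 5,7,3',4'-tetra-O-TBS-3-O-TES-(+)-epicatechin
Conditions: TBSCl (4.4 equiv), imidazole, DMF, rt; then TESCl (2 equiv), DMAP (cat.), rt
Reagents that add atoms: tert-butyldimethylsilyl chloride, CC(C)(C)[Si](C)(C)Cl; triethylsilyl chloride, CC[Si](CC)(CC)Cl
Why: One-pot sequential silylation, phenols first and then the hindered 3-hydroxyl with the smaller silyl chloride, which gives a 3-O group that comes off with the phenolic ethers in the last step.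

Step 10
Reactants: 15 5,7,3',4'-tetra-O-TBS-3-O-TES-(+)-epicatechin
Product: 16 (2S,3S,4R)-4-hydroxy-5,7,3',4'-tetra-O-TBS-3-O-TES-flavan (3,4-trans)
Conditions: DDQ (1.5 equiv), CH2Cl2/H2O, rt
Reagents that add atoms: water, O
Why: DDQ benzylic oxidation at C4 with capture of the cation by water trans to the 3-silyloxy group; this stereocentre is erased in the next step.

Step 11
Reactants: 16 (2S,3S,4R)-4-hydroxy-5,7,3',4'-tetra-O-TBS-3-O-TES-flavan
Product: 17 (2S,3R)-5,7,3',4'-tetra-O-TBS-3-O-TES-flavan-4-one (2,3-cis)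
Conditions: Dess–Martin periodinane (1.3 equiv), CH2Cl2, 0 °C to rt
Reagents that add atoms: none
Why: Dess–Martin oxidation of the benzylic alcohol under near-neutral conditions, which should leave the 2,3-cis relationship next to the new ketone intact.

Step 12
Reactants: 17 (2S,3R)-5,7,3',4'-tetra-O-TBS-3-O-TES-flavan-4-one
Product: 18 (2S,3S,4S)-4-hydroxy-5,7,3',4'-tetra-O-TBS-3-O-TES-flavan (all-cis)
Conditions: NaBH4, CeCl3·7H2O, MeOH/THF, −78 °C
Reagents that add atoms: none
Why: Luche reduction, in which hydride adds to C4 from the face opposite the axial 3-silyloxy group to give the 3,4-cis alcohol, with cerium tempering the alkoxide and so the risk of silyl transfer from O5.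

Step 13
Reactants: 6 4β-[3-formyl-2-hydroxy-4,6-bis(TBS-oxy)phenyl]-5,7,3',4'-tetra-O-TBS-epicatechin; 13 S-[(E)-2-(3,4-bis(TBS-oxy)phenyl)ethenyl]-(1S,4S,5S)-isothiocineolium triflate
Product: 22 8-(5,7,3',4'-tetra-O-TBS-epicatechin-4β-yl)-5,7,3',4'-tetra-O-TBS-(2R)-flavan 3,4-oxide with the oxirane oxygen syn to the 2-aryl group, via sodium phenoxide 19 (not isolated), via sulfonium ylide 20 (not isolated), via betaine 21 (not isolated)
Conditions: NaH (1.05 equiv), THF, 0 °C; then 13 (1.2 equiv) in CH2Cl2, −40 °C to rt; cold NaHCO3 work-up, product used at once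
Reagents that add atoms: none
Why: Proposed new method: the phenoxide adds reversibly to the aryl-bearing carbon of the alkenylsulfonium salt (oxa-Michael) to give ylide 20, whose carbanion (C3) attacks the ortho formyl carbon (C4), forming the C3–C4 bond and ring C of the middle unit (6-exo-trig), and the alkoxide then displaces the sulfide at C3 with inversion (3-exo-tet) to close the oxirane. The closest known reaction types are the vinylsulfonium epoxy-annulation of amino aldehydes and amino ketones and the Corey–Chaykovsky epoxidation, here extended to a phenoxide nucleophile and a 2-aryl-substituted vinylsulfonium salt. In the chair-like transition state the 2-aryl group, the sulfonium group at C3 and the developing alkoxide at C4 are all equatorial, which gives the 2,3-trans-3,4-trans betaine 21; inversion at C3 then places the oxirane oxygen syn to the 2-aryl group, a face that direct epoxidation of a flav-3-ene would not reach. The absolute sense at C3, and through the chair also at C2 and C4, is set by the chiral sulfide, which shields one face of the ylide; because the oxa-Michael step is reversible, the C2 epimers of the ylide interconvert and only the matched one should cyclise. The step needs face selectivity relative to the epicatechin unit already present at C8, and this is secured by the reagent and not left to the remote resident stereocentres; the free 3-hydroxyl of that unit is far less acidic than the phenol and is not deprotonated by one equivalent of NaH.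

Step 14
Reactants: 22 middle-unit 3,4-oxide; 18 (2S,3S,4S)-4-hydroxy-5,7,3',4'-tetra-O-TBS-3-O-TES-flavan
Product: 23 fully silylated trimer: dodeca-O-TBS (all phenols) and 3-O-TES (lower unit) derivative of the target; middle unit (2R,3R,4S), lower unit (2S,3S,4S)
Conditions: 18 (1.5 equiv), PPTS (0.1 equiv), 4 Å molecular sieves, CH2Cl2, −40 to 0 °C
Reagents that add atoms: none
Why: Acid-catalysed opening of the electron-rich benzylic oxirane, in which the alcohol attacks C4 (stabilised by ring A) anti to the departing oxirane oxygen to give the 3,4-trans ether and free the 3-hydroxyl, while PPTS is too weak to ionise the 4-hydroxyl of 18, so its stereocentres should be untouched.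

Step 15
Reactants: 23 fully silylated trimer
Product: 24 CNP0310719.1 (target)
Conditions: HF·pyridine (excess), pyridine, THF, 0 °C to rt; Me3SiOMe quench; Sephadex LH-20
Reagents that add atoms: none
Why: Fluoride-induced cleavage of the twelve aryl silyl ethers and the one triethylsilyl ether under pyridine-buffered conditions, chosen because hydrogenolysis, stronger acid or base would endanger the bis-benzylic C4–O–C4 ether.

Compound list
1 | (−)-epicatechin, (2R,3R) | Oc1cc(O)c2c(c1)O[C@H](c1ccc(O)c(O)c1)[C@H](O)C2 | starting material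
2 | 5,7,3',4'-tetra-O-TBS-(−)-epicatechin | CC(C)(C)[Si](C)(C)Oc1cc(O[Si](C)(C)C(C)(C)C)c2c(c1)O[C@H](c1ccc(O[Si](C)(C)C(C)(C)C)c(O[Si](C)(C)C(C)(C)C)c1)[C@H](O)C2 | intermediate
3 | (2R,3R,4S)-4-(2-ethoxyethoxy)-5,7,3',4'-tetra-O-TBS-flavan-3-ol | CC(C)(C)[Si](C)(C)Oc1cc(O[Si](C)(C)C(C)(C)C)c2c(c1)O[C@H](c1ccc(O[Si](C)(C)C(C)(C)C)c(O[Si](C)(C)C(C)(C)C)c1)[C@H](O)[C@H]2OCCOCC | intermediate
4 | 2,4,6-trihydroxybenzaldehyde | O=Cc1c(O)cc(O)cc1O | starting material
5 | 4β-(3-formyl-2,4,6-trihydroxyphenyl)-5,7,3',4'-tetra-O-TBS-epicatechin | CC(C)(C)[Si](C)(C)Oc1cc(O[Si](C)(C)C(C)(C)C)c2c(c1)O[C@H](c1ccc(O[Si](C)(C)C(C)(C)C)c(O[Si](C)(C)C(C)(C)C)c1)[C@H](O)[C@H]2c1c(O)cc(O)c(C=O)c1O | intermediate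
6 | 4β-[3-formyl-2-hydroxy-4,6-bis(TBS-oxy)phenyl]-5,7,3',4'-tetra-O-TBS-epicatechin | CC(C)(C)[Si](C)(C)Oc1cc(O[Si](C)(C)C(C)(C)C)c2c(c1)O[C@H](c1ccc(O[Si](C)(C)C(C)(C)C)c(O[Si](C)(C)C(C)(C)C)c1)[C@H](O)[C@H]2c1c(O[Si](C)(C)C(C)(C)C)cc(O[Si](C)(C)C(C)(C)C)c(C=O)c1O | intermediate
7 | 3,4-bis(TBS-oxy)benzaldehyde | O=Cc1ccc(O[Si](C)(C)C(C)(C)C)c(O[Si](C)(C)C(C)(C)C)c1 | starting material
8 | 3,4-bis(TBS-oxy)styrene | C=Cc1ccc(O[Si](C)(C)C(C)(C)C)c(O[Si](C)(C)C(C)(C)C)c1 | intermediate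
9 | (S)-(−)-limonene | CC1=CC[C@H](CC1)C(C)=C | starting material
10 | (1S,4S,5S)-isothiocineole | C[C@H]1CC[C@H]2C[C@@H]1SC2(C)C | intermediate
11 | (1S,4S,5S)-isothiocineole S-oxide (oxygen exo) | C[C@H]1CC[C@H]2C[C@@H]1[S@](=O)C2(C)C | intermediate
12 | S-triflyloxysulfonium triflate of 11 | C[C@H]1CC[C@H]2C[C@@H]1[S@+](OS(=O)(=O)C(F)(F)F)C2(C)C.[O-]S(=O)(=O)C(F)(F)F | intermediate
13 | S-[(E)-2-(3,4-bis(TBS-oxy)phenyl)ethenyl]-(1S,4S,5S)-isothiocineolium triflate | C[C@H]1CC[C@H]2C[C@@H]1[S@+](/C=C/c1ccc(O[Si](C)(C)C(C)(C)C)c(O[Si](C)(C)C(C)(C)C)c1)C2(C)C.[O-]S(=O)(=O)C(F)(F)F | intermediate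
14 | (+)-epicatechin, (2S,3S) | Oc1cc(O)c2c(c1)O[C@@H](c1ccc(O)c(O)c1)[C@@H](O)C2 | starting material
15 | 5,7,3',4'-tetra-O-TBS-3-O-TES-(+)-epicatechin | CC(C)(C)[Si](C)(C)Oc1cc(O[Si](C)(C)C(C)(C)C)c2c(c1)O[C@@H](c1ccc(O[Si](C)(C)C(C)(C)C)c(O[Si](C)(C)C(C)(C)C)c1)[C@@H](O[Si](CC)(CC)CC)C2 | intermediate
16 | (2S,3S,4R)-4-hydroxy-5,7,3',4'-tetra-O-TBS-3-O-TES-flavan (3,4-trans) | CC(C)(C)[Si](C)(C)Oc1cc(O[Si](C)(C)C(C)(C)C)c2c(c1)O[C@@H](c1ccc(O[Si](C)(C)C(C)(C)C)c(O[Si](C)(C)C(C)(C)C)c1)[C@@H](O[Si](CC)(CC)CC)[C@@H]2O | intermediate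
17 | (2S,3R)-5,7,3',4'-tetra-O-TBS-3-O-TES-flavan-4-one (2,3-cis) | CC(C)(C)[Si](C)(C)Oc1cc(O[Si](C)(C)C(C)(C)C)c2c(c1)O[C@@H](c1ccc(O[Si](C)(C)C(C)(C)C)c(O[Si](C)(C)C(C)(C)C)c1)[C@@H](O[Si](CC)(CC)CC)C2=O | intermediate
18 | (2S,3S,4S)-4-hydroxy-5,7,3',4'-tetra-O-TBS-3-O-TES-flavan (all-cis) | CC(C)(C)[Si](C)(C)Oc1cc(O[Si](C)(C)C(C)(C)C)c2c(c1)O[C@@H](c1ccc(O[Si](C)(C)C(C)(C)C)c(O[Si](C)(C)C(C)(C)C)c1)[C@@H](O[Si](CC)(CC)CC)[C@H]2O | intermediate
19 | sodium phenoxide of 6 | CC(C)(C)[Si](C)(C)Oc1cc(O[Si](C)(C)C(C)(C)C)c2c(c1)O[C@H](c1ccc(O[Si](C)(C)C(C)(C)C)c(O[Si](C)(C)C(C)(C)C)c1)[C@H](O)[C@H]2c1c(O[Si](C)(C)C(C)(C)C)cc(O[Si](C)(C)C(C)(C)C)c(C=O)c1[O-].[Na+] | intermediate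
20 | sulfonium ylide from oxa-Michael addition (C2 as in the product; carbanion at C3) | C[C@H]1CC[C@H]2C[C@@H]1[S@+]([CH-][C@@H](c1ccc(O[Si](C)(C)C(C)(C)C)c(O[Si](C)(C)C(C)(C)C)c1)Oc1c(C=O)c(O[Si](C)(C)C(C)(C)C)cc(O[Si](C)(C)C(C)(C)C)c1[C@H]1c3c(O[Si](C)(C)C(C)(C)C)cc(O[Si](C)(C)C(C)(C)C)cc3O[C@H](c3ccc(O[Si](C)(C)C(C)(C)C)c(O[Si](C)(C)C(C)(C)C)c3)[C@@H]1O)C2(C)C | intermediate
21 | 2,3-trans-3,4-trans betaine (3-sulfonium, 4-alkoxide) | C[C@H]1CC[C@H]2C[C@@H]1[S@+]([C@@H]3[C@@H](c1ccc(O[Si](C)(C)C(C)(C)C)c(O[Si](C)(C)C(C)(C)C)c1)Oc1c([C@H]4c5c(O[Si](C)(C)C(C)(C)C)cc(O[Si](C)(C)C(C)(C)C)cc5O[C@H](c5ccc(O[Si](C)(C)C(C)(C)C)c(O[Si](C)(C)C(C)(C)C)c5)[C@@H]4O)c(O[Si](C)(C)C(C)(C)C)cc(O[Si](C)(C)C(C)(C)C)c1[C@H]3[O-])C2(C)C | intermediate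
22 | middle-unit 3,4-oxide (oxirane syn to the 2-aryl group) carrying the upper unit at C8 | CC(C)(C)[Si](C)(C)Oc1cc(O[Si](C)(C)C(C)(C)C)c2c(c1)O[C@H](c1ccc(O[Si](C)(C)C(C)(C)C)c(O[Si](C)(C)C(C)(C)C)c1)[C@H](O)[C@H]2c1c(O[Si](C)(C)C(C)(C)C)cc(O[Si](C)(C)C(C)(C)C)c2c1O[C@H](c1ccc(O[Si](C)(C)C(C)(C)C)c(O[Si](C)(C)C(C)(C)C)c1)[C@@H]3O[C@H]23 | intermediate
23 | fully silylated trimer (twelve phenolic TBS ethers; 3-O-TES on the lower unit) | CC(C)(C)[Si](C)(C)Oc1cc(O[Si](C)(C)C(C)(C)C)c2c(c1)O[C@H](c1ccc(O[Si](C)(C)C(C)(C)C)c(O[Si](C)(C)C(C)(C)C)c1)[C@H](O)[C@H]2c1c(O[Si](C)(C)C(C)(C)C)cc(O[Si](C)(C)C(C)(C)C)c2c1O[C@H](c1ccc(O[Si](C)(C)C(C)(C)C)c(O[Si](C)(C)C(C)(C)C)c1)[C@H](O)[C@H]2O[C@H]1c2c(O[Si](C)(C)C(C)(C)C)cc(O[Si](C)(C)C(C)(C)C)cc2O[C@@H](c2ccc(O[Si](C)(C)C(C)(C)C)c(O[Si](C)(C)C(C)(C)C)c2)[C@H]1O[Si](CC)(CC)CC | intermediate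
24 | CNP0310719.1: (2R,3R)-epicatechin linked 4β→C8 to a (2R,3R,4S)-flavan-3,4-diol unit whose 4-oxygen is etherified to C4 of a (2S,3S,4S) all-cis flavan-3,4-diol unit | Oc1cc(O)c2c(c1)O[C@H](c1ccc(O)c(O)c1)[C@H](O)[C@H]2c1c(O)cc(O)c2c1O[C@H](c1ccc(O)c(O)c1)[C@H](O)[C@H]2O[C@H]1c2c(O)cc(O)cc2O[C@@H](c2ccc(O)c(O)c2)[C@H]1O | target

Total steps: 15. Longest linear sequence: 7 steps (steps 1, 2, 3, 4, 13, 14, 15, from 1 to 24).

Steps most likely to fail

1. Step 13 (proposed new method). The ylide may add through the mismatched face, or it may revert by loss of phenoxide faster than it attacks the hindered, electron-rich aldehyde. The betaine alkoxide may also take a silyl group from O5 before it reaches the anti-periplanar conformer needed for oxirane closure. The fallback uses known chemistry, sets out from 6 and 8 and returns at 22. Cross-metathesis of 8 with (Z)-but-2-ene-1,4-diyl dimethyl dicarbonate (second-generation Grubbs catalyst) would give the (E)-cinnamyl methyl carbonate F1. Asymmetric allylic etherification of phenol 6 with F1 ([Ir(cod)Cl]2 with a BINOL-derived bis(1-phenylethyl)amine phosphoramidite ligand, THF) would give the branched aryl allyl ether F2, with the benzylic centre (the future C2) set by the ligand. Wittig methylenation (Ph3P=CH2) would turn the aldehyde into the styrene F3, and ring-closing metathesis (second-generation Grubbs catalyst) would close ring C through the same C3–C4 bond as the flav-3-ene F4. NBS in wet THF would add bromine anti to the 2-aryl group and water at C4 to give the bromohydrin F5, and DBU would close it with inversion at C3 to the syn oxirane 22.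

2. Step 14. The oxirane may rearrange by hydride shift to a ketone, or be captured by adventitious nucleophiles before the hindered secondary alcohol reaches C4. The fallback sets out from 22 and returns at 23. Thiophenol would open 22 trans at C4 without added acid to give the stable 4β-phenylthio-3-ol F6. Thiophilic activation of F6 (AgOTf, 2,6-di-tert-butyl-4-methylpyridine, CH2Cl2, −40 °C) in the presence of 18 would then deliver the ether, with the alcohol entering trans to the 3-hydroxyl and no free Brønsted acid present.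

3. Step 8. The activated sulfoxide may fragment, sulfenylate the electron-rich arene of 8 in place of its alkene, or be too hindered at sulfur to accept the alkene. The fallback sets out from 8 and returns at 22. Diphenyl sulfoxide, Tf2O and 8 under the same conditions would give the achiral (E)-styryl diphenylsulfonium triflate F7, a member of a known reagent class. Used with 6 under the conditions of step 13, F7 would leave the ring-face selectivity to the substrate alone, and the unwanted ring diastereomer would be removed by chromatography after step 14.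

Further compounds
F1 | step 13 | (E)-3-[3,4-bis(TBS-oxy)phenyl]allyl methyl carbonate | COC(=O)OC/C=C/c1ccc(O[Si](C)(C)C(C)(C)C)c(O[Si](C)(C)C(C)(C)C)c1
F2 | step 13 | branched aryl allyl ether of 6 (benzylic centre as future C2) | CC(C)(C)[Si](C)(C)Oc1cc(O[Si](C)(C)C(C)(C)C)c2c(c1)O[C@H](c1ccc(O[Si](C)(C)C(C)(C)C)c(O[Si](C)(C)C(C)(C)C)c1)[C@H](O)[C@H]2c1c(O[Si](C)(C)C(C)(C)C)cc(O[Si](C)(C)C(C)(C)C)c(C=O)c1O[C@H](c1ccc(O[Si](C)(C)C(C)(C)C)c(O[Si](C)(C)C(C)(C)C)c1)C=C
F3 | step 13 | diene from methylenation of F2 | CC(C)(C)[Si](C)(C)Oc1cc(O[Si](C)(C)C(C)(C)C)c2c(c1)O[C@H](c1ccc(O[Si](C)(C)C(C)(C)C)c(O[Si](C)(C)C(C)(C)C)c1)[C@H](O)[C@H]2c1c(O[Si](C)(C)C(C)(C)C)cc(O[Si](C)(C)C(C)(C)C)c(C=C)c1O[C@H](c1ccc(O[Si](C)(C)C(C)(C)C)c(O[Si](C)(C)C(C)(C)C)c1)C=C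
F4 | step 13 | (2S)-flav-3-ene carrying the upper unit at C8 | CC(C)(C)[Si](C)(C)Oc1cc(O[Si](C)(C)C(C)(C)C)c2c(c1)O[C@H](c1ccc(O[Si](C)(C)C(C)(C)C)c(O[Si](C)(C)C(C)(C)C)c1)[C@H](O)[C@H]2c1c(O[Si](C)(C)C(C)(C)C)cc(O[Si](C)(C)C(C)(C)C)c2c1O[C@H](c1ccc(O[Si](C)(C)C(C)(C)C)c(O[Si](C)(C)C(C)(C)C)c1)C=C2
F5 | step 13 | bromohydrin (3-bromo anti to the 2-aryl group, 4-hydroxyl syn) | CC(C)(C)[Si](C)(C)Oc1cc(O[Si](C)(C)C(C)(C)C)c2c(c1)O[C@H](c1ccc(O[Si](C)(C)C(C)(C)C)c(O[Si](C)(C)C(C)(C)C)c1)[C@H](O)[C@H]2c1c(O[Si](C)(C)C(C)(C)C)cc(O[Si](C)(C)C(C)(C)C)c2c1O[C@H](c1ccc(O[Si](C)(C)C(C)(C)C)c(O[Si](C)(C)C(C)(C)C)c1)[C@@H](Br)[C@@H]2O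
F6 | step 14 | 4β-phenylthio-3-ol of the middle unit (2,3-cis-3,4-trans) | CC(C)(C)[Si](C)(C)Oc1cc(O[Si](C)(C)C(C)(C)C)c2c(c1)O[C@H](c1ccc(O[Si](C)(C)C(C)(C)C)c(O[Si](C)(C)C(C)(C)C)c1)[C@H](O)[C@H]2c1c(O[Si](C)(C)C(C)(C)C)cc(O[Si](C)(C)C(C)(C)C)c2c1O[C@H](c1ccc(O[Si](C)(C)C(C)(C)C)c(O[Si](C)(C)C(C)(C)C)c1)[C@H](O)[C@H]2Sc1ccccc1
F7 | step 8 | (E)-[2-(3,4-bis(TBS-oxy)phenyl)ethenyl]diphenylsulfonium triflate | c1ccc(cc1)[S+](/C=C/c1ccc(O[Si](C)(C)C(C)(C)C)c(O[Si](C)(C)C(C)(C)C)c1)c1ccccc1.[O-]S(=O)(=O)C(F)(F)F
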